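We decide to follow G by its loss rate, and to ask how that pseudo-first-order rate depends on cJ.

common to all: D 0.50 M (in portions, 2)
- Friday's: J 0.76 M; run made earlier; portions every 1.0 h
- Wednesday's: J 2.8 M; run made earlier; portions every 1.0 h
- autumn: J 2.00 M; the portions of D follow each other after 1.0 h, the first at the start; time 2.5 h
- dusk: J 0.600 M; the portions of D follow each other after 1.0 h, the first at the start; time 2.5 h

| run | time / min | G / % | D / % |
|---|---|---|---|
| Friday's | 20.0 | 9.3 | 31.5 |
| Friday's | 40.0 | 11.2 | 20.3 |
| Friday's | 60.0 | 9.6 | 13.2 |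
| Friday's | 80.0 | 15.8 | 44.7 |
| Wednesday's | 6.00 | 12.2 | 27.1 |
| Wednesday's | 15.0 | 16.6 | 12.8 |
| Wednesday's | 30.0 | 10.5 | 2.5 |
| Wednesday's | 80.0 | 15.7 | 10.3 |

(scatter of a reading: 0.5 percentage points)

1. which of these holds the largest part of the D at the end of autumn (G / E / D / Z)
2. which of these holds the largest part of the D at the end of dusk (G / E / D / Z)
3. final G in autumn, as a percentage of the D charged



Between two readings, G's balance gives this rate: the D lost times the share going to G, minus the change in G, over mean G times the interval. We read that share as 53.3 % from Wednesday's first reading, where G is counted net of what it had already lost. Wednesday's run, from 15.0 min to 30.0 min, then gives 0.0570 min⁻¹ near cJ = 2.59 M, counting one J per D lost. Friday's run, from 40.0 min to 60.0 min, gives 0.0259 min⁻¹ near 0.594 M. The rise of the rate per unit of cJ, our clearance slope, reads 0.0156 L mol⁻¹ min⁻¹.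

Each D takes at most two J, so autumn's cJ stays between 1.00 M and 2.00 M, and the slope puts G's loss rate between 0.0322 min⁻¹ and 0.0478 min⁻¹. From above: take Friday's G at 80.0 min plus all of its D, as if made at once, and decay it at the slower rate, which leaves 6.34 %. Counting just the share of that D brings this to 4.15 %, an estimate and no strict bound, as the share is a reading. From below: Wednesday's G alone at the faster rate leaves 0.552 %. Adding the share of Wednesday's D tightens this to 0.745 %.

The forecast gave 2.3 %, from 1.2 % to 4 %, which stands inside our bracket. It saw that “its loss is not proportional to J”, and it named Z for autumn and E for dusk.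

Autumn ends with G at 3.26 %, inside the bracket, and Z is largest at 42.0 %. Of the four species asked about, dusk ends with D largest at 27.5 %, above E at 21.0 %.

    D + G → Q (k = 8.00 × 10⁻⁵ L mol⁻¹ s⁻¹)
    D + J → G (k = 3.90 × 10⁻⁴ L mol⁻¹ s⁻¹)
    D + J → E (k = 1.80 × 10⁻⁴ L mol⁻¹ s⁻¹)
    G → L (k = 3.30 × 10⁻⁴ s⁻¹)
    J + E → Z (k = 4.10 × 10⁻⁵ L mol⁻¹ s⁻¹)
    J + G → Z (k = 2.20 × 10⁻⁴ L mol⁻¹ s⁻¹)

At the end of autumn J stands at 64.8 % of its charge, and the slope turns that into a loss rate of 0.0368 min⁻¹, a half-life for G of 18.8 min. The neighbouring flask is autumn read at 1.5 h. The same two rates, run from 80.0 min, bracket its G between 13.1 % and 28.7 %, and that flask holds 15.3 %.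

The readings are calculated for substances that don't exist; noise was put on by code.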